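**Strategy**

The route rests on closing the carbocycle (C4a–C5–C6–C7–C8–C8a) last, by forming C5–C6 on a finished pyran ring. The feature exploited is the doubly vinylogous ester O2–C3=C4–C4a=C5–C6=O: C5 is the exocyclic carbon of a 4-methylenepyran, the anhydrobase of a 4-methylpyrylium, and C6 is an acyl carbon. The precursor is an acyclic enynal whose acyl group carries C7 inside a lactic-acid-derived dioxolanone, a temporary ring that fixes the C7 configuration and activates C6. In one operation acid closes the pyrylium, base unmasks the anhydrobase, C5 attacks the dioxolanone carbonyl, pivalaldehyde is expelled and the freed C7 alkoxide is propionylated.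

Key step: step 7

**Remarks on the chemistry**

- Numbering: the isochromene numbering of the target (C1, O2, C3, C4, C4a, C5–C8, C8a) is used for the corresponding atoms of all intermediates.
- Assumption: 6 and 14 are drawn as the (E)-isomers (formyl group cis to chlorine or to the alkyne). The other geometrical isomer is expected to equilibrate with it under the acid of step 7 and is carried along.
- The C7 descriptor is S in 17 and 18 and R in 19 with the same spatial arrangement, because chlorine at C5 raises the CIP rank of C6 above C8.

**Route**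

Step 1
Reactants: 1 (S)-lactic acid; 2 pivalaldehyde
Product: 3 (2S,5S)-2-tert-butyl-5-methyl-1,3-dioxolan-4-one
Conditions: TsOH·H2O (cat.), H2SO4 (cat.), pentane, reflux, Dean–Stark; crystallization from pentane/Et2O, −78 °C
Reagents that add atoms: none
Why: Acid-catalysed acetalization with azeotropic removal of water closes the dioxolanone without touching the lactic acid centre, and the acetal centre C2 is set under thermodynamic control cis to the methyl group, the cis isomer being purified by crystallization (first stage of self-regeneration of stereocentres).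

Step 2
Reactants: 3 (2S,5S)-2-tert-butyl-5-methyl-1,3-dioxolan-4-one; 4 diketene
Product: 5 (2S,5R)-2-tert-butyl-5-methyl-5-(3-oxobutanoyl)-1,3-dioxolan-4-one
Conditions: LDA, THF, −78 °C; then 4, −78 → −40 °C; AcOH
Reagents that add atoms: none
Why: The lithium enolate is C-acylated by the lactone carbonyl of diketene (Claisen-type enolate acylation) on the face opposite to the tert-butyl group at C2, so the acyl group takes the place of the former hydrogen and the quaternary centre (the later C7) is regenerated as 5R; ring opening of diketene gives the diketonate directly, so no second equivalent of base is needed.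

Step 3
Reactants: 5 (2S,5R)-2-tert-butyl-5-methyl-5-(3-oxobutanoyl)-1,3-dioxolan-4-one
Product: 6 (2S,5R)-2-tert-butyl-5-[(2E)-3-chloro-2-formylbut-2-enoyl]-5-methyl-1,3-dioxolan-4-one
Conditions: POCl3, DMF, CH2Cl2, 0 °C → rt; then ice-water
Reagents that add atoms: N,N-dimethylformamide CN(C)C=O (formyl carbon); phosphoryl chloride O=P(Cl)(Cl)Cl (chlorine); water O (formyl oxygen)
Why: Vilsmeier–Haack–Arnold chloroformylation of a 1,3-dicarbonyl compound: the chloroiminium ion formylates the central carbon (C8a) and the enol oxygen of the unhindered acetyl group is exchanged for chloride at C4a, the other ketone being shielded by the quaternary centre; no stereocentre is affected.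

Step 4
Reactants: 7 (S)-2-methylbutan-1-ol; 8 2-(triphenylphosphoranylidene)propanal
Product: 10 (2E,4S)-2,4-dimethylhex-2-enal, via (S)-2-methylbutanal 9 (not isolated)
Conditions: TEMPO (cat.), PhI(OAc)2, CH2Cl2, rt; then 8, toluene, 80 °C
Reagents that add atoms: none
Why: TEMPO-catalysed oxidation gives the configurationally labile α-branched aldehyde 9, which is consumed in the same flask by the stabilized ylide in an (E)-selective Wittig reaction without added base, so the (S)-centre should be retained.

Step 5
Reactants: 10 (2E,4S)-2,4-dimethylhex-2-enal; 11 diethyl [3-(trimethylsilyl)prop-2-yn-1-yl]phosphonate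
Product: 13 (3E,5E,7S)-5,7-dimethylnona-3,5-dien-1-yne, via silylated dienyne 12 (not isolated)
Conditions: 11, LiN(SiMe3)2, THF, −78 °C; then 10, −78 → 0 °C; then K2CO3 (cat.), MeOH, rt
Reagents that add atoms: none
Why: Horner–Wadsworth–Emmons olefination of the enal with the lithiated propargylphosphonate is expected to give the (3E)-alkene, and methanolysis of the C–Si bond in the same flask frees the terminal alkyne.

Step 6
Reactants: 6 (2S,5R)-2-tert-butyl-5-[(2E)-3-chloro-2-formylbut-2-enoyl]-5-methyl-1,3-dioxolan-4-one; 13 (3E,5E,7S)-5,7-dimethylnona-3,5-dien-1-yne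
Product: 14 (2S,5R)-2-tert-butyl-5-[(2E,6E,8E,10S)-2-formyl-3,8,10-trimethyldodeca-2,6,8-trien-4-ynoyl]-5-methyl-1,3-dioxolan-4-one
Conditions: PdCl2(PPh3)2 (cat.), CuI (cat.), Et3N, THF, 0 °C
Reagents that add atoms: none
Why: Sonogashira coupling of the doubly activated vinyl chloride (a vinylogous acid chloride, as in couplings of β-chlorovinyl aldehydes) should proceed at 0 °C with retention of the alkene geometry, and the short, cold exposure to the tertiary amine should leave the acidic C5 methyl group and the dioxolanone untouched.

Step 7
Reactants: 14 (2S,5R)-2-tert-butyl-5-[(2E,6E,8E,10S)-2-formyl-3,8,10-trimethyldodeca-2,6,8-trien-4-ynoyl]-5-methyl-1,3-dioxolan-4-one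
Product: 18 (7S)-3-[(1E,3E,5S)-3,5-dimethylhepta-1,3-dien-1-yl]-7-methyl-6,8-dioxo-7,8-dihydro-6H-isochromen-7-yl propanoate (5-deschloro-sclerketide B), via pyrylium tetrafluoroborate 15 (not isolated), via methylenepyran anhydrobase 16 (not isolated), via tertiary alcohol 17 (not isolated)
Conditions: HBF4·OEt2, CH2Cl2, −40 → 0 °C; then added slowly to iPr2NEt, CH2Cl2 (high dilution), −40 °C → rt; then (EtCO)2O, DMAP (cat.), rt
Reagents that add atoms: propionic anhydride CCC(=O)OC(=O)CC
Why: Proposed new method: HBF4 promotes attack of the coplanar formyl oxygen on the alkyne carbon that bears the dienyl group (6-endo-dig, protonation at C4), which closes the pyran ring as the aromatic 3-acyl-4-methylpyrylium 15; the closest known type is the Brønsted-acid cyclization of 2-alkynyl aryl aldehydes to isochromenylium tetrafluoroborates. iPr2NEt then removes a proton from the 4-methyl group, and the exocyclic carbon C5 of the methylenepyran 16 attacks the dioxolanone carbonyl C6 (6-exo-trig, Dieckmann-type), which closes the carbocycle C4a–C5–C6–C7–C8–C8a as the last ring; the closest known type is the C-acylation of pyrylium anhydrobases by acyl chlorides and anhydrides, here extended to an acetal-activated lactone. The tetrahedral intermediate collapses with loss of pivalaldehyde, loss of the second C5 proton restores the doubly vinylogous ester of 17, and the tertiary alkoxide is esterified in the same flask by propionic anhydride under DMAP catalysis. No stereocentre is formed: C7 was set in step 2, is quaternary and cannot epimerize. The order of ring closure is secured by the order of addition, because C5 is not nucleophilic in acid, and the metal-free acid avoids the 5-exo furyl-carbene pathway that π-acidic metals open for ene-yne-carbonyl compounds; the formyl oxygen is preferred over the ketone oxygen because the ketone is twisted out of plane by its quaternary neighbour while the alkene isomers equilibrate through the propargylic cation. The 4-methyl protons are far more acidic than the remote allylic C–H at the side-chain stereocentre, so a hindered amine at low temperature and high dilution should keep the (S)-centre intact and suppress intermolecular condensation of 16 with unreacted 15.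

Step 8
Reactants: 18 (7S)-3-[(1E,3E,5S)-3,5-dimethylhepta-1,3-dien-1-yl]-7-methyl-6,8-dioxo-7,8-dihydro-6H-isochromen-7-yl propanoate
Product: 19 sclerketide B, (7R)-5-chloro-3-[(1E,3E,5S)-3,5-dimethylhepta-1,3-dien-1-yl]-7-methyl-6,8-dioxo-7,8-dihydro-6H-isochromen-7-yl propanoate
Conditions: NCS, MeCN, 0 °C → rt
Reagents that add atoms: N-chlorosuccinimide O=C1CCC(=O)N1Cl
Why: Electrophilic chlorination at C5, the α-carbon of the doubly vinylogous ester and the most electron-rich position of the chromophore, followed by loss of the C5 proton (halogenation of azaphilones with N-halosuccinimides); the side-chain diene is conjugated to the acceptor system and less nucleophilic, and no stereocentre is touched.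

**Compound list**

1 | (S)-lactic acid | C[C@H](O)C(=O)O | starting material
2 | pivalaldehyde | CC(C)(C)C=O | starting material
3 | (2S,5S)-2-tert-butyl-5-methyl-1,3-dioxolan-4-one (cis) | C[C@@H]1O[C@H](C(C)(C)C)OC1=O | intermediate
4 | diketene (4-methylideneoxetan-2-one) | C=C1CC(=O)O1 | starting material
5 | (2S,5R)-2-tert-butyl-5-methyl-5-(3-oxobutanoyl)-1,3-dioxolan-4-one | C[C@]1(C(=O)CC(C)=O)O[C@H](C(C)(C)C)OC1=O | intermediate
6 | (2S,5R)-2-tert-butyl-5-[(2E)-3-chloro-2-formylbut-2-enoyl]-5-methyl-1,3-dioxolan-4-one | C[C@]1(C(=O)/C(C=O)=C(/Cl)C)O[C@H](C(C)(C)C)OC1=O | intermediate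
7 | (S)-2-methylbutan-1-ol | CC[C@H](C)CO | starting material
8 | 2-(triphenylphosphoranylidene)propanal | CC(C=O)=P(c1ccccc1)(c1ccccc1)c1ccccc1 | starting material
9 | (S)-2-methylbutanal | CC[C@H](C)C=O | intermediate
10 | (2E,4S)-2,4-dimethylhex-2-enal | O=C/C(C)=C/[C@@H](C)CC | intermediate
11 | diethyl [3-(trimethylsilyl)prop-2-yn-1-yl]phosphonate | CCOP(=O)(CC#C[Si](C)(C)C)OCC | starting material
12 | trimethyl[(3E,5E,7S)-5,7-dimethylnona-3,5-dien-1-yn-1-yl]silane | C[Si](C)(C)C#C/C=C/C(C)=C/[C@@H](C)CC | intermediate
13 | (3E,5E,7S)-5,7-dimethylnona-3,5-dien-1-yne | C#C/C=C/C(C)=C/[C@@H](C)CC | intermediate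
14 | (2S,5R)-2-tert-butyl-5-[(2E,6E,8E,10S)-2-formyl-3,8,10-trimethyldodeca-2,6,8-trien-4-ynoyl]-5-methyl-1,3-dioxolan-4-one | C[C@]1(C(=O)/C(C=O)=C(/C#C/C=C/C(C)=C/[C@@H](C)CC)C)O[C@H](C(C)(C)C)OC1=O | intermediate
15 | 3-{[(2S,4R)-2-tert-butyl-4-methyl-5-oxo-1,3-dioxolan-4-yl]carbonyl}-6-[(1E,3E,5S)-3,5-dimethylhepta-1,3-dien-1-yl]-4-methylpyrylium tetrafluoroborate | C[C@]1(C(=O)c2c[o+]c(/C=C/C(C)=C/[C@@H](C)CC)cc2C)O[C@H](C(C)(C)C)OC1=O.F[B-](F)(F)F | intermediate
16 | (2S,5R)-2-tert-butyl-5-({6-[(1E,3E,5S)-3,5-dimethylhepta-1,3-dien-1-yl]-4-methylidene-4H-pyran-3-yl}carbonyl)-5-methyl-1,3-dioxolan-4-one | C[C@]1(C(=O)C2=COC(/C=C/C(C)=C/[C@@H](C)CC)=CC2=C)O[C@H](C(C)(C)C)OC1=O | intermediate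
17 | (7S)-3-[(1E,3E,5S)-3,5-dimethylhepta-1,3-dien-1-yl]-7-hydroxy-7-methyl-6H-isochromene-6,8(7H)-dione | O[C@]1(C)C(=O)C2=COC(/C=C/C(C)=C/[C@@H](C)CC)=CC2=CC1=O | intermediate
18 | (7S)-3-[(1E,3E,5S)-3,5-dimethylhepta-1,3-dien-1-yl]-7-methyl-6,8-dioxo-7,8-dihydro-6H-isochromen-7-yl propanoate | CCC(=O)O[C@]1(C)C(=O)C2=COC(/C=C/C(C)=C/[C@@H](C)CC)=CC2=CC1=O | intermediate
19 | sclerketide B, (7R)-5-chloro-3-[(1E,3E,5S)-3,5-dimethylhepta-1,3-dien-1-yl]-7-methyl-6,8-dioxo-7,8-dihydro-6H-isochromen-7-yl propanoate | CCC(=O)O[C@]1(C)C(=O)C2=COC(/C=C/C(C)=C/[C@@H](C)CC)=CC2=C(Cl)C1=O | target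

**Step count**

Total steps: 8. Longest linear sequence: 6 (steps 1, 2, 3, 6, 7, 8).

**Steps most likely to fail**

Step 7 (proposed new method). The methylenepyran may fail to attack the lactone carbonyl, because proton exchange or self-condensation with unreacted pyrylium can outrun the ring closure; closure through the ketone oxygen or erosion of the side-chain centre by the base are further risks. The fallback changes the acyl donor to an anhydride, the documented partner for C-acylation of pyrylium anhydrobases, and keeps the carbocycle as the last ring. It sets out from 14: HBF4·OEt2 in CH2Cl2 gives the pyrylium salt 15, which is precipitated with Et2O and isolated. The acetal of 15 is hydrolysed in cold aqueous HBF4/AcOH (the pyrylium ring persists in strong acid; the product is kept cold because it is a β-keto acid) to the α-hydroxy acid pyrylium salt F1. Propionic anhydride with catalytic HBF4 esterifies the tertiary alcohol and converts the acid into the mixed propionic anhydride F2. Slow addition of the mixed anhydride to iPr2NEt at high dilution then forms the methylenepyran, whose exocyclic carbon C5 is acylated by the nearer anhydride carbonyl through a six-membered transition state. The fallback comes back to the route at 18.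

Step 3. Chlorination may occur at the hindered ketone oxygen, or the γ-methyl group may be formylated a second time by excess chloroiminium ion. The fallback places halide and formyl group through an alkyne, so that their positions are fixed by connectivity. It sets out from 3: LDA, then N-methoxy-N-methylbut-2-ynamide, gives the ynone F3 with the same facial control as step 2. MgI2 and monomeric formaldehyde in CH2Cl2 add iodide to C4a and the resulting iodo-allenolate to formaldehyde (halo-aldol, the iodide variant of the Morita–Baylis–Hillman reaction) to give the β-iodo allylic alcohol F4. Dess–Martin periodinane oxidizes it to the iodo enal F5, which takes the place of 6 in the Sonogashira coupling of step 6. The fallback comes back to the route at 14.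

Step 6. The amine and the copper salt may trigger premature deprotonation of the γ-methyl group with attack on the dioxolanone, addition of the amine to the vinyl chloride, or copper-carbene chemistry of the ene-yne-carbonyl product. The fallback transfers the alkyne under neutral, copper-free conditions. It sets out from 13: n-BuLi, then Bu3SnCl, gives the alkynylstannane F6, and Stille coupling of this stannane with 6 (Pd2(dba)3, AsPh3, THF, rt) needs no base. The fallback comes back to the route at 14.

**Further compounds**

F1 | step 7 | 3-[(2R)-2-carboxy-2-hydroxypropanoyl]-6-[(1E,3E,5S)-3,5-dimethylhepta-1,3-dien-1-yl]-4-methylpyrylium tetrafluoroborate | C[C@](O)(C(=O)O)C(=O)c1c[o+]c(/C=C/C(C)=C/[C@@H](C)CC)cc1C.F[B-](F)(F)F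
F2 | step 7 | 6-[(1E,3E,5S)-3,5-dimethylhepta-1,3-dien-1-yl]-4-methyl-3-[(2R)-2-methyl-3-oxo-2-(propanoyloxy)-3-(propanoyloxy)propanoyl]pyrylium tetrafluoroborate (mixed anhydride) | C[C@](OC(=O)CC)(C(=O)OC(=O)CC)C(=O)c1c[o+]c(/C=C/C(C)=C/[C@@H](C)CC)cc1C.F[B-](F)(F)F
F3 | step 3 | (2S,5R)-5-(but-2-ynoyl)-2-tert-butyl-5-methyl-1,3-dioxolan-4-one | C[C@]1(C(=O)C#CC)O[C@H](C(C)(C)C)OC1=O
F4 | step 3 | (2S,5R)-2-tert-butyl-5-[(2E)-2-(hydroxymethyl)-3-iodobut-2-enoyl]-5-methyl-1,3-dioxolan-4-one | C[C@]1(C(=O)/C(CO)=C(/I)C)O[C@H](C(C)(C)C)OC1=O
F5 | step 3 | (2S,5R)-2-tert-butyl-5-[(2E)-2-formyl-3-iodobut-2-enoyl]-5-methyl-1,3-dioxolan-4-one | C[C@]1(C(=O)/C(C=O)=C(/I)C)O[C@H](C(C)(C)C)OC1=O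
F6 | step 6 | tributyl[(3E,5E,7S)-5,7-dimethylnona-3,5-dien-1-yn-1-yl]stannane | CCCC[Sn](CCCC)(CCCC)C#C/C=C/C(C)=C/[C@@H](C)CC
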